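A neighbour flask with 0.0065 M of Q comes at the end; first comes the flask charged with 0.026 M.

    E ⇌ X (K1 = 2.0, k1 = 0.032 min⁻¹)
    X ⇌ Z (K2 = 0.44, k2 = 0.022 min⁻¹)
    Z ⇌ E (k3 = 0.029 min⁻¹)
    X ⇌ L (K4 = 1.5, k4 = 0.64 min⁻¹)
    Q ⇌ E, rate k5*(cs5 - [E]) while solid is left; crystals form when [E] > cs5 (cs5 = 1.5 mM, k5 = 0.021 min⁻¹)

Q 0.026 M; time 3.0 d

- Q is a solid; its amount is given per volume of the solution
- at the start none of Q is in solution
- what has only dissolved of Q counts as not reacted
- the reaction counts as stopped when no species that holds the Q changes by six tenths of a point or more over the second half of the time
- run time (flask): 3.0 d

1. why nothing more happens at 3.0 d, or that something still does (for what has run out or reacted, a solid counts together with what of it has only dissolved) (it is still moving / forward and back rates have come level / all of Q has reacted)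
2. part of the Q that has turned into other species by 3.0 d (what has only dissolved does not count)
3. the X standing at 3.0 d, as a percentage of the Q charged
4. the L standing at 3.0 d, as a percentage of the Q charged

Here is my reckoning for this flask, following the rate at which Q dissolves. You start at k5 times cs5, which is 0.0315 mM min⁻¹, and that rate falls in step with the gap cs5 − cE. If X, Z and L follow E at their balance, then for each part kept as E, X takes 2.0, Z 0.880 and L 3.00 parts. The solution must therefore take in 6.88 parts to raise cE by one, and the slowing time is that figure over k5, 328 min. The balance is a fair assumption, since E and X relax with a half-life of 0.241 h, shorter than the slowing time.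

In logarithms, the rate drops a decade every 12.6 h, so 3.0 d holds 5.73 decades. If X and Z lag and a decade lasts twice as long, the run still holds 2.87 decades. I expect the rates to have come level.

Adding up the falling rate gives the uptake, the start rate times the slowing time, 10.3 mM. The charge is more than the uptake, so solid stays. One part in 6.88 of the uptake remains as E, which leaves a conversion of 33.9%, with X at 11.5% and L at 17.3%.

The forecast says forward and back rates have come level, with conversion 33.9% (range 33% to 34.8%), X 11.5% and L 17.3%, holding that “the flask has fully levelled out by 3 days”.

The simulation gives forward and back rates have come level, with conversion 33.9%, X 11.5% and L 17.3%. Left until 30.0 d, this flask still shows a conversion of 33.9%. The reckoned uptake of this flask is 39.6% of its charge, and at 3.00 d its solid Q stands at 60.3%. The neighbour flask, with 0.0065 M of Q, is charged with less than the uptake. In the neighbour flask solid Q ends at 0%, with 15% of its charge still there as dissolved E, and its conversion ends at 85.5%; the share of what dissolves that the reckoning does not keep as E is 85.5%.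

The numbers of this flask are those of an exercise.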